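**Strategy.** The arylglycerol of unit A is made as a ring that the target does not contain: C7–OH and C9–OH lie 1,3 across the aryloxy carbon C8, so C7, C8, C9 and both oxygens are folded into a trans-1,3-dioxane. One catalytic asymmetric Prins reaction of an (E)-styryl aryl ether (ring A–C7H=C8H–O–ring B) with two formaldehyde units forms C8–C9 and C7–O, closes that ring and sets both stereocentres of unit A. The precursor carries a benzyloxy donor on ring A and a cyano acceptor (the future aldehyde of ring B) on ring B. Units B and E are then attached to (−)-syringaresinol by auxiliary-controlled glycolate aldol reactions.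

Key step: step 4

Labels: in each arylglycerol unit C7 is the benzylic CH–O, C8 the CH–OAr and C9 the CH2–O. Ring A (unit A) and ring E (unit E) are the terminal guaiacyl rings, ring B belongs to unit B, and rings C and D are the syringyl rings of the furofuran core (ring C carries unit B, ring D carries unit E).

Assumption: the antipode of the chiral acid that gives the (4R,5S) dioxane is found by screening both enantiomers, and the configuration of 9 is checked at diol 11 against material from the auxiliary route given under the fallbacks.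

Step 1
Reactants: 1 4-(benzyloxy)-3-methoxybenzaldehyde; 2 malonic acid
Product: 4 (E)-3-[4-(benzyloxy)-3-methoxyphenyl]prop-2-enoic acid, via arylidenemalonic acid 3 (not isolated)
Conditions: pyridine, piperidine (cat.), 100 °C
Reagents that add atoms: none
Why: Knoevenagel–Doebner condensation, in which the arylidenemalonic acid loses CO2 in hot pyridine to give the conjugated acid with the thermodynamically preferred (E) geometry.

Step 2
Reactants: 4 (E)-3-[4-(benzyloxy)-3-methoxyphenyl]prop-2-enoic acid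
Product: 5 1-(benzyloxy)-4-[(E)-2-bromoethenyl]-2-methoxybenzene
Conditions: N-bromosuccinimide (1.0 equiv), LiOAc (0.2 equiv), MeCN/H2O, rt, dark
Reagents that add atoms: N-bromosuccinimide, O=C1CCC(=O)N1Br
Why: Catalytic Hunsdiecker-type bromodecarboxylation, in which bromination at the carboxyl-bearing alkene carbon of the electron-rich cinnamate and decarboxylative elimination should give the (E)-bromostyrene stereoselectively and faster than ring bromination.

Step 3
Reactants: 5 1-(benzyloxy)-4-[(E)-2-bromoethenyl]-2-methoxybenzene; 6 4-hydroxy-3-methoxybenzonitrile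
Product: 7 4-{[(E)-2-(4-benzyloxy-3-methoxyphenyl)ethenyl]oxy}-3-methoxybenzonitrile
Conditions: CuI (10 mol %), N,N-dimethylglycine hydrochloride (30 mol %), Cs2CO3, 1,4-dioxane, 90 °C
Reagents that add atoms: none
Why: Ullmann-type copper-catalysed C–O coupling of a phenol with a vinyl bromide, which proceeds with retention of alkene geometry and tolerates the nitrile.

Step 4
Reactants: 7 4-{[(E)-2-(4-benzyloxy-3-methoxyphenyl)ethenyl]oxy}-3-methoxybenzonitrile; 8 formaldehyde (first CH2O unit, charged as paraformaldehyde)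
Product: 9 4-{[(4R,5S)-4-(4-benzyloxy-3-methoxyphenyl)-1,3-dioxan-5-yl]oxy}-3-methoxybenzonitrile
Conditions: (CH2O)n (6 equiv of CH2O, of which two are incorporated per molecule of 7), chiral confined imino-imidodiphosphate Brønsted acid built on two 3,3'-diaryl-BINOL units (5 mol %), anhydrous CHCl3/cyclohexane, 0 °C to rt
Reagents that add atoms: formaldehyde (second CH2O unit, from the same paraformaldehyde charge), C=O
Why: Proposed new method: formaldehyde protonated inside the chiral ion pair is attacked by C8 of the (E)-enol ether (C8–C9 bond) while the charge develops at C7, where the 4-benzyloxyphenyl ring stabilises it as a quinone-methide-type oxocarbenium; the new C9 oxygen adds the second formaldehyde and the hemiacetal oxygen closes on C7 (C7–O bond), so that 7 and two CH2O units give 9 with nothing split off. The closest known reaction type is the confined-Brønsted-acid-catalysed asymmetric intermolecular Prins reaction of styrenes with paraformaldehyde to 4-aryl-1,3-dioxanes. The dioxane closes 6-exo-trig with respect to the quinoid C7=C1 bond of ring A, through a chair that places aryl and aryloxy trans-diequatorial. C8 (S) is set in the C–C bond-forming step by the catalyst pocket, which shields one alkene face, and C7 (R) follows from the trans closure, which is also the thermodynamic outcome if the benzylic C–O bond forms reversibly, so the erythro relation of unit A results. The step needs C–C bond formation at C8 and not at C7, a trans ring and one alkene face: the first rests on the donor–acceptor design (para-benzyloxy on ring A; para-cyano on ring B, a stronger resonance acceptor than a carboxylic ester that pulls the enol-ether oxygen lone pair into ring B and is inert to acid and formaldehyde), the second on the (E) geometry and the chair, the third on the catalyst.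

Step 5
Reactants: 9 4-{[(4R,5S)-4-(4-benzyloxy-3-methoxyphenyl)-1,3-dioxan-5-yl]oxy}-3-methoxybenzonitrile
Product: 11 4-{[(1R,2S)-1-(4-benzyloxy-3-methoxyphenyl)-1,3-dihydroxypropan-2-yl]oxy}-3-methoxybenzonitrile, via bipyridinium silyl ether 10 (not isolated)
Conditions: Me3SiOTf (2.5 equiv), 2,2'-bipyridyl (3.5 equiv), CH2Cl2, 0 °C to rt; then H2O, rt
Reagents that add atoms: none
Why: Silyl triflate/2,2'-bipyridyl cleavage of a methylene acetal, in which silylation of an acetal oxygen opens the O–CH2–O unit, bipyridyl traps the CH2 carbon as an N-alkoxymethylpyridinium salt and water releases the diol under buffered conditions, so that the C7–O and C9–O bonds stay intact and C7 and C8 keep their configuration.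

Step 6
Reactants: 11 4-{[(1R,2S)-1-(4-benzyloxy-3-methoxyphenyl)-1,3-dihydroxypropan-2-yl]oxy}-3-methoxybenzonitrile
Product: 13 4-{[(1R,2S)-1-(4-benzyloxy-3-methoxyphenyl)-1,3-dihydroxypropan-2-yl]oxy}-3-methoxybenzaldehyde, via aluminated aldimine 12 (not isolated)
Conditions: iBu2AlH (4 equiv), CH2Cl2, −78 to −40 °C; then aq. KNaC4H4O6, rt
Reagents that add atoms: water, O
Why: Partial reduction of an aryl nitrile with iBu2AlH stops at the N-aluminated aldimine, which hydrolyses to the aldehyde on work-up, while the two hydroxyls are only held as aluminium alkoxides.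

Step 7
Reactants: 13 4-{[(1R,2S)-1-(4-benzyloxy-3-methoxyphenyl)-1,3-dihydroxypropan-2-yl]oxy}-3-methoxybenzaldehyde
Product: 14 (1R,2S)-1-(4-benzyloxy-3-methoxyphenyl)-2-(4-formyl-2-methoxyphenoxy)propane-1,3-diyl diacetate
Conditions: Ac2O, pyridine, DMAP (cat.), CH2Cl2, 0 °C to rt
Reagents that add atoms: acetic anhydride, CC(=O)OC(C)=O
Why: Nucleophile-catalysed O-acylation masks both hydroxyls as acetates, which are inert to a boron enolate and leave with the other esters in step 16, and does not touch the aldehyde.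

Step 8
Reactants: 15 sinapyl alcohol (2 equiv)
Product: 16 (±)-syringaresinol
Conditions: FeCl3·6H2O (2.2 equiv), acetone/H2O, rt
Reagents that add atoms: none
Why: Biomimetic oxidative phenol coupling, in which the phenoxyl radicals join C8–C8' (both ortho positions are blocked by methoxy groups) and the two quinone methides are trapped 5-exo by the C9 hydroxyls, giving the cis-fused furofuran with both aryl groups exo as the racemate.

Step 9
Reactants: 16 (±)-syringaresinol
Product: 17 (−)-syringaresinol (1R,3aS,4R,6aS)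
Conditions: preparative chiral HPLC, cellulose tris(3,5-dimethylphenylcarbamate) phase, hexane/iPrOH
Reagents that add atoms: none
Why: Resolution by chromatography on a polysaccharide chiral phase should separate the enantiomers of this rigid C2-symmetric diphenol, the levorotatory one being kept and its identity confirmed against the commercial natural product.

Step 10
Reactants: 17 (−)-syringaresinol; 18 (S)-4-benzyl-3-(chloroacetyl)oxazolidin-2-one (0.9 equiv)
Product: 19 mono-ether of 17 carrying the (S)-oxazolidinone glycolyl group on the ring-D oxygen, ring-C phenol free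
Conditions: K2CO3 (1.2 equiv), DMF, rt
Reagents that add atoms: none
Why: Williamson etherification of a phenoxide with an α-chloro imide, in which a slight deficit of 18 should make the mono-ether the main product (the two phenols are equivalent), with unreacted 17 recovered and the bis-ether removed by chromatography.

Step 11
Reactants: 19 mono-ether imide; 1 4-(benzyloxy)-3-methoxybenzaldehyde
Product: 21 (S)-4-benzyl-3-[(2S,3R)-3-(4-benzyloxy-3-methoxyphenyl)-3-hydroxy-2-(ring-D aryloxy)propanoyl]oxazolidin-2-one with ring-C phenol free, via boron enolate 20 (not isolated)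
Conditions: nBu2BOTf (2.2 equiv), iPr2NEt (2.6 equiv), CH2Cl2, 0 °C; then 1, −78 to 0 °C; pH 7 buffer, MeOH, H2O2
Reagents that add atoms: none
Why: Evans syn-aldol reaction, in which the (Z)-dibutylboron enolate reacts through a chair Zimmerman–Traxler transition state on the face away from the benzyl group of the (S)-auxiliary and sets C8 and C7 of unit E in the threo relation (7R,8R after reduction), the phenol being only transiently O-borylated by the second equivalent of nBu2BOTf.

Step 12
Reactants: 21 threo aldol adduct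
Product: 22 (1R,2R)-1-(4-benzyloxy-3-methoxyphenyl)-2-(ring-D aryloxy)propane-1,3-diol on the syringaresinol core, ring-C phenol free
Conditions: NaBH4 (4 equiv), THF/H2O, 0 °C to rt
Reagents that add atoms: none
Why: Reductive removal of the auxiliary, in which borohydride reduces the activated exocyclic imide carbonyl to the C9 primary alcohol and leaves both stereocentres untouched.

Step 13
Reactants: 22 threo diol of unit E
Product: 23 (1S,2R)-1-(4-benzyloxy-3-methoxyphenyl)-2-(ring-D aryloxy)propane-1,3-diyl bis(4-nitrobenzoate), ring-C phenol free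
Conditions: PPh3, DIAD, 4-nitrobenzoic acid (5 equiv each), THF, 0 °C to rt
Reagents that add atoms: 4-nitrobenzoic acid, O=C(O)c1ccc(cc1)[N+](=O)[O-]
Why: Mitsunobu reaction, which esterifies C9–OH and displaces the activated benzylic C7–OH by 4-nitrobenzoate with SN2 inversion (threo 7R,8R to erythro 7S,8R), while the far less acidic phenol is not deprotonated beside the carboxylic acid and should stay free.

Step 14
Reactants: 23 erythro bis(4-nitrobenzoate); 18 (S)-4-benzyl-3-(chloroacetyl)oxazolidin-2-one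
Product: 24 ether of 23 carrying the (S)-oxazolidinone glycolyl group on the ring-C oxygen
Conditions: K2CO3, DMF, rt to 40 °C
Reagents that add atoms: none
Why: Williamson etherification of the remaining hindered phenol with the α-chloro imide under mild carbonate conditions that leave the 4-nitrobenzoates intact.

Step 15
Reactants: 24 glycolyl imide; 14 A–B aldehyde diacetate
Product: 26 (2S,3R)-β-hydroxy imide joining ring B (C7 of unit B) to the ring-C glycolate carbon (C8 of unit B), via boron enolate 25 (not isolated)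
Conditions: nBu2BOTf (1.15 equiv), iPr2NEt (1.3 equiv), CH2Cl2, 0 °C; then 14, −78 to 0 °C; pH 7 buffer, MeOH, H2O2
Reagents that add atoms: none
Why: Evans syn-aldol reaction, in which the same (S)-auxiliary and chair transition state as in step 11 set C7 and C8 of unit B in the threo relation (7R,8R after reduction), the acetates and 4-nitrobenzoates being inert to the boron enolate.

Step 16
Reactants: 26 β-hydroxy imide
Product: 28 dibenzyl ether of the target (rings A and E O-benzyl; six free hydroxyls), via tetraester diol 27 (not isolated)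
Conditions: NaBH4, THF/H2O, 0 °C; then K2CO3, MeOH, rt
Reagents that add atoms: none
Why: Borohydride reduction of the imide gives C9–OH of unit B, and Zemplén-type transesterification then removes the two acetates and two 4-nitrobenzoates by acyl–oxygen cleavage, so no stereocentre is touched.

Step 17
Reactants: 28 dibenzyl ether of the target
Product: 29 CNP0316493.1
Conditions: H2 (1 atm), Pd/C (10 % palladium on carbon), EtOAc/MeOH, rt
Reagents that add atoms: none
Why: Hydrogenolysis of the two phenolic benzyl ethers over palladium under neutral conditions is much faster than cleavage of the benzylic alcohols or of the furofuran C–O bonds.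

**Compound list**

1 | 4-(benzyloxy)-3-methoxybenzaldehyde | O=Cc1ccc(OCc2ccccc2)c(OC)c1 | starting material
2 | malonic acid | OC(=O)CC(=O)O | starting material
3 | 2-[4-(benzyloxy)-3-methoxybenzylidene]malonic acid | OC(=O)C(=Cc1ccc(OCc2ccccc2)c(OC)c1)C(=O)O | intermediate
4 | (E)-3-[4-(benzyloxy)-3-methoxyphenyl]prop-2-enoic acid | OC(=O)/C=C/c1ccc(OCc2ccccc2)c(OC)c1 | intermediate
5 | 1-(benzyloxy)-4-[(E)-2-bromoethenyl]-2-methoxybenzene | Br/C=C/c1ccc(OCc2ccccc2)c(OC)c1 | intermediate
6 | 4-hydroxy-3-methoxybenzonitrile | N#Cc1ccc(O)c(OC)c1 | starting material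
7 | 4-{[(E)-2-(4-benzyloxy-3-methoxyphenyl)ethenyl]oxy}-3-methoxybenzonitrile | N#Cc1ccc(O/C=C/c2ccc(OCc3ccccc3)c(OC)c2)c(OC)c1 | intermediate
8 | formaldehyde, charged as paraformaldehyde (SMILES of the monomer) | C=O | starting material
9 | 4-{[(4R,5S)-4-(4-benzyloxy-3-methoxyphenyl)-1,3-dioxan-5-yl]oxy}-3-methoxybenzonitrile | COc1cc([C@H]2OCOC[C@@H]2Oc3ccc(C#N)cc3OC)ccc1OCc4ccccc4 | intermediate
10 | N-alkoxymethyl-2,2'-bipyridinium triflate of the ring-opened acetal (C7–O–CH2–N+, C9–OSiMe3; 1R,2S) | COc1cc([C@@H](OC[n+]2ccccc2-c3ccccn3)[C@H](CO[Si](C)(C)C)Oc4ccc(C#N)cc4OC)ccc1OCc5ccccc5.[O-]S(=O)(=O)C(F)(F)F | intermediate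
11 | 4-{[(1R,2S)-1-(4-benzyloxy-3-methoxyphenyl)-1,3-dihydroxypropan-2-yl]oxy}-3-methoxybenzonitrile | COc1cc([C@@H](O)[C@H](CO)Oc2ccc(C#N)cc2OC)ccc1OCc3ccccc3 | intermediate
12 | N-(diisobutylaluminio)aldimine of 13 with both hydroxyls as diisobutylaluminium alkoxides (1R,2S) | CC(C)C[Al](CC(C)C)N=Cc1ccc(O[C@@H](CO[Al](CC(C)C)CC(C)C)[C@H](O[Al](CC(C)C)CC(C)C)c2ccc(OCc3ccccc3)c(OC)c2)c(OC)c1 | intermediate
13 | 4-{[(1R,2S)-1-(4-benzyloxy-3-methoxyphenyl)-1,3-dihydroxypropan-2-yl]oxy}-3-methoxybenzaldehyde | COc1cc([C@@H](O)[C@H](CO)Oc2ccc(C=O)cc2OC)ccc1OCc3ccccc3 | intermediate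
14 | (1R,2S)-1-(4-benzyloxy-3-methoxyphenyl)-2-(4-formyl-2-methoxyphenoxy)propane-1,3-diyl diacetate | COc1cc([C@@H](OC(C)=O)[C@H](COC(C)=O)Oc2ccc(C=O)cc2OC)ccc1OCc3ccccc3 | intermediate
15 | sinapyl alcohol, 4-[(E)-3-hydroxyprop-1-enyl]-2,6-dimethoxyphenol | COc1cc(/C=C/CO)cc(OC)c1O | starting material
16 | (±)-syringaresinol (1:1 mixture of both enantiomers) | Oc1c(OC)cc([C@@H]2OC[C@@H]3[C@H]2CO[C@H]3c4cc(OC)c(O)c(OC)c4)cc1OC.Oc1c(OC)cc([C@H]2OC[C@H]3[C@@H]2CO[C@@H]3c4cc(OC)c(O)c(OC)c4)cc1OC | intermediate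
17 | (−)-syringaresinol, 4,4'-[(1R,3aS,4R,6aS)-tetrahydro-1H,3H-furo[3,4-c]furan-1,4-diyl]bis(2,6-dimethoxyphenol) | Oc1c(OC)cc([C@@H]2OC[C@@H]3[C@H]2CO[C@H]3c4cc(OC)c(O)c(OC)c4)cc1OC | intermediate
18 | (S)-4-benzyl-3-(chloroacetyl)oxazolidin-2-one | O=C(CCl)N1[C@@H](Cc2ccccc2)COC1=O | starting material
19 | (S)-4-benzyl-3-{[4-((1R,3aS,4R,6aS)-4-(4-hydroxy-3,5-dimethoxyphenyl)tetrahydro-1H,3H-furo[3,4-c]furan-1-yl)-2,6-dimethoxyphenoxy]acetyl}oxazolidin-2-one | Oc1c(OC)cc([C@@H]2OC[C@@H]3[C@H]2CO[C@H]3c4cc(OC)c(OCC(=O)N5[C@@H](Cc6ccccc6)COC5=O)c(OC)c4)cc1OC | intermediate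
20 | (Z)-dibutylboron enolate of 19, ring-C phenol O-dibutylborylated | CCCCB(CCCC)Oc1c(OC)cc([C@@H]2OC[C@@H]3[C@H]2CO[C@H]3c4cc(OC)c(O/C=C(\OB(CCCC)CCCC)N5[C@@H](Cc6ccccc6)COC5=O)c(OC)c4)cc1OC | intermediate
21 | Evans adduct of unit E: (2S,3R)-3-(4-benzyloxy-3-methoxyphenyl)-3-hydroxy-2-(ring-D aryloxy)propanoyl imide of the (S)-auxiliary, ring-C phenol free | Oc1c(OC)cc([C@@H]2OC[C@@H]3[C@H]2CO[C@H]3c4cc(OC)c(O[C@H](C(=O)N5[C@@H](Cc6ccccc6)COC5=O)[C@H](O)c7ccc(OCc8ccccc8)c(OC)c7)c(OC)c4)cc1OC | intermediate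
22 | threo diol of unit E (7R,8R) on the core, ring-C phenol free | Oc1c(OC)cc([C@@H]2OC[C@@H]3[C@H]2CO[C@H]3c4cc(OC)c(O[C@H](CO)[C@H](O)c5ccc(OCc6ccccc6)c(OC)c5)c(OC)c4)cc1OC | intermediate
23 | erythro bis(4-nitrobenzoate) of unit E (7S,8R) on the core, ring-C phenol free | Oc1c(OC)cc([C@@H]2OC[C@@H]3[C@H]2CO[C@H]3c4cc(OC)c(O[C@H](COC(=O)c5ccc(cc5)[N+](=O)[O-])[C@@H](OC(=O)c6ccc(cc6)[N+](=O)[O-])c7ccc(OCc8ccccc8)c(OC)c7)c(OC)c4)cc1OC | intermediate
24 | 23 etherified on the ring-C oxygen with the (S)-4-benzyl-2-oxo-oxazolidin-3-yl glycolyl group | O=C(COc1c(OC)cc([C@@H]2OC[C@@H]3[C@H]2CO[C@H]3c4cc(OC)c(O[C@H](COC(=O)c5ccc(cc5)[N+](=O)[O-])[C@@H](OC(=O)c6ccc(cc6)[N+](=O)[O-])c7ccc(OCc8ccccc8)c(OC)c7)c(OC)c4)cc1OC)N9[C@@H](Cc%10ccccc%10)COC9=O | intermediate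
25 | (Z)-dibutylboron enolate of 24 | CCCCB(CCCC)O/C(=C\Oc1c(OC)cc([C@@H]2OC[C@@H]3[C@H]2CO[C@H]3c4cc(OC)c(O[C@H](COC(=O)c5ccc(cc5)[N+](=O)[O-])[C@@H](OC(=O)c6ccc(cc6)[N+](=O)[O-])c7ccc(OCc8ccccc8)c(OC)c7)c(OC)c4)cc1OC)N9[C@@H](Cc%10ccccc%10)COC9=O | intermediate
26 | Evans adduct of unit B: (2S,3R)-β-hydroxy imide; unit A as diacetate (7R,8S), unit E as bis(4-nitrobenzoate) (7S,8R), rings A and E O-benzyl | COc1cc([C@@H](OC(C)=O)[C@H](COC(C)=O)Oc2ccc([C@@H](O)[C@@H](C(=O)N3[C@@H](Cc4ccccc4)COC3=O)Oc5c(OC)cc([C@@H]6OC[C@@H]7[C@H]6CO[C@H]7c8cc(OC)c(O[C@H](COC(=O)c9ccc(cc9)[N+](=O)[O-])[C@@H](OC(=O)c9ccc(cc9)[N+](=O)[O-])c%10ccc(OCc%11ccccc%11)c(OC)c%10)c(OC)c8)cc5OC)cc2OC)ccc1OCc%12ccccc%12 | intermediate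
27 | tetraester diol: unit B as free threo diol (7R,8R), unit A diacetate, unit E bis(4-nitrobenzoate), rings A and E O-benzyl | COc1cc([C@@H](OC(C)=O)[C@H](COC(C)=O)Oc2ccc([C@@H](O)[C@@H](CO)Oc3c(OC)cc([C@@H]4OC[C@@H]5[C@H]4CO[C@H]5c6cc(OC)c(O[C@H](COC(=O)c7ccc(cc7)[N+](=O)[O-])[C@@H](OC(=O)c7ccc(cc7)[N+](=O)[O-])c8ccc(OCc9ccccc9)c(OC)c8)c(OC)c6)cc3OC)cc2OC)ccc1OCc9ccccc9 | intermediate
28 | dibenzyl ether of the target (ring A and ring E phenols O-benzyl, all six alcohols free) | COc1cc([C@@H](O)[C@H](CO)Oc2ccc([C@@H](O)[C@@H](CO)Oc3c(OC)cc([C@@H]4OC[C@@H]5[C@H]4CO[C@H]5c6cc(OC)c(O[C@H](CO)[C@@H](O)c7ccc(OCc8ccccc8)c(OC)c7)c(OC)c6)cc3OC)cc2OC)ccc1OCc9ccccc9 | intermediate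
29 | CNP0316493.1 (unit A 7R,8S; unit B 7R,8R; core 1R,3aS,4R,6aS; unit E 7S,8R) | COc1cc([C@@H](O)[C@H](CO)Oc2ccc([C@@H](O)[C@@H](CO)Oc3c(OC)cc([C@@H]4OC[C@@H]5[C@H]4CO[C@H]5c4cc(OC)c(O[C@H](CO)[C@@H](O)c5ccc(O)c(OC)c5)c(OC)c4)cc3OC)cc2OC)ccc1O | target

**Step count and risks**

Total: 17 steps. Longest linear sequence: 10 steps (steps 8–17 from sinapyl alcohol; the A–B branch, steps 1–7 followed by 15–17, is equally long).

Step 4 (new method). C–C bond formation may take place at C7 instead of C8 if enol-ether polarisation wins, the enol ether may be hydrolysed by traces of water before it reacts, or the alkene faces may be poorly distinguished. The fallback uses known chemistry, sets out from 6 and 1 and returns at 11. Compound 6 is O-alkylated with (R)-4-benzyl-3-(chloroacetyl)oxazolidin-2-one (K2CO3, DMF) to the aryloxyacetyl imide F1. An Evans syn-aldol reaction (nBu2BOTf, iPr2NEt) with 1 should give the aldol adduct F2, and NaBH4 the threo diol F3. A double Mitsunobu esterification with 4-nitrobenzoic acid, with inversion at C7, should give the erythro bis(4-nitrobenzoate) F4, and K2CO3/MeOH then gives 11, from which step 6 onwards is unchanged.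

Step 5. Ionisation of the benzylic C7–O bond of the 4-benzyloxyphenyl-substituted acetal may compete with cleavage at the CH2 carbon and erode the erythro configuration, or the methylene acetal may resist opening. The fallback sets out from 9 and returns at 11. Hydrogenolysis (H2, Pd/C, EtOAc) gives the phenol F5 and acetylation (Ac2O, pyridine) the aryl acetate F6, whose ring A is no longer a strong donor. Classical acetolysis (Ac2O, cat. H2SO4, 0 °C) should then open the acetal without C7 ionisation to the acetoxymethyl ether triacetate F7 (its regioisomer converges). Methanolysis (K2CO3, MeOH) gives the phenolic triol F8, and phenol-selective benzylation (benzyl bromide, K2CO3, acetone) leads back to 11.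

Step 13. Substitution at the electron-rich benzylic carbinol may leak into an SN1 pathway with partial retention, elimination towards a C7=C8 enol ether may compete, or the free phenol may be alkylated. The fallback replaces substitution by oxidation and diastereoselective reduction; it sets out from 22 and returns at 24. The phenol of 22 is first etherified with 18 (K2CO3, DMF) to the imide threo diol F9. The benzylic C7–OH alone is oxidised with 2,3-dichloro-5,6-dicyano-1,4-benzoquinone to the aryl ketone F10. Chelation-controlled reduction with Zn(BH4)2 (Et2O, −20 °C), with hydride delivered to the face opposite C9 in the chelate between C7=O and the C8 aryloxy oxygen, should favour the erythro diol F11, the minor threo isomer being removed by chromatography. Acylation with 4-nitrobenzoyl chloride and pyridine then gives 24.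

**Further compounds**

F1 | step 4 | (R)-4-benzyl-3-[(4-cyano-2-methoxyphenoxy)acetyl]oxazolidin-2-one | N#Cc1ccc(OCC(=O)N2[C@H](Cc3ccccc3)COC2=O)c(OC)c1
F2 | step 4 | (R)-4-benzyl-3-[(2R,3S)-3-(4-benzyloxy-3-methoxyphenyl)-2-(4-cyano-2-methoxyphenoxy)-3-hydroxypropanoyl]oxazolidin-2-one | N#Cc1ccc(O[C@@H](C(=O)N2[C@H](Cc3ccccc3)COC2=O)[C@@H](O)c4ccc(OCc5ccccc5)c(OC)c4)c(OC)c1
F3 | step 4 | 4-{[(1S,2S)-1-(4-benzyloxy-3-methoxyphenyl)-1,3-dihydroxypropan-2-yl]oxy}-3-methoxybenzonitrile | N#Cc1ccc(O[C@@H](CO)[C@@H](O)c2ccc(OCc3ccccc3)c(OC)c2)c(OC)c1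
F4 | step 4 | (1R,2S)-1-(4-benzyloxy-3-methoxyphenyl)-2-(4-cyano-2-methoxyphenoxy)propane-1,3-diyl bis(4-nitrobenzoate) | N#Cc1ccc(O[C@@H](COC(=O)c2ccc(cc2)[N+](=O)[O-])[C@H](OC(=O)c3ccc(cc3)[N+](=O)[O-])c4ccc(OCc5ccccc5)c(OC)c4)c(OC)c1
F5 | step 5 | 4-{[(4R,5S)-4-(4-hydroxy-3-methoxyphenyl)-1,3-dioxan-5-yl]oxy}-3-methoxybenzonitrile | COc1cc([C@H]2OCOC[C@@H]2Oc3ccc(C#N)cc3OC)ccc1O
F6 | step 5 | 4-[(4R,5S)-5-(4-cyano-2-methoxyphenoxy)-1,3-dioxan-4-yl]-2-methoxyphenyl acetate | COc1cc([C@H]2OCOC[C@@H]2Oc3ccc(C#N)cc3OC)ccc1OC(C)=O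
F7 | step 5 | (2S,3R)-3-(acetoxymethoxy)-3-(4-acetoxy-3-methoxyphenyl)-2-(4-cyano-2-methoxyphenoxy)propyl acetate | COc1cc([C@@H](OCOC(C)=O)[C@H](COC(C)=O)Oc2ccc(C#N)cc2OC)ccc1OC(C)=O
F8 | step 5 | 4-{[(1R,2S)-1,3-dihydroxy-1-(4-hydroxy-3-methoxyphenyl)propan-2-yl]oxy}-3-methoxybenzonitrile | COc1cc([C@@H](O)[C@H](CO)Oc2ccc(C#N)cc2OC)ccc1O
F9 | step 13 | 22 etherified on the ring-C oxygen with the (S)-oxazolidinone glycolyl group, unit E threo diol (7R,8R) | O=C(COc1c(OC)cc([C@@H]2OC[C@@H]3[C@H]2CO[C@H]3c4cc(OC)c(O[C@H](CO)[C@H](O)c5ccc(OCc6ccccc6)c(OC)c5)c(OC)c4)cc1OC)N7[C@@H](Cc8ccccc8)COC7=O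
F10 | step 13 | C7 ketone of F9 (unit E: aryl ketone, C8 R, C9–OH free) | O=C(COc1c(OC)cc([C@@H]2OC[C@@H]3[C@H]2CO[C@H]3c4cc(OC)c(O[C@H](CO)C(=O)c5ccc(OCc6ccccc6)c(OC)c5)c(OC)c4)cc1OC)N7[C@@H](Cc8ccccc8)COC7=O
F11 | step 13 | erythro diol (7S,8R) corresponding to F9 | O=C(COc1c(OC)cc([C@@H]2OC[C@@H]3[C@H]2CO[C@H]3c4cc(OC)c(O[C@H](CO)[C@@H](O)c5ccc(OCc6ccccc6)c(OC)c5)c(OC)c4)cc1OC)N7[C@@H](Cc8ccccc8)COC7=O
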